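**Strategy.** Ring B together with C17 and the gem-dimethyl carbon C4 (labdane numbering) is a hidden p-menthane. (R)-Carvone supplies C5–C10: its stereocentre becomes C5, its carbonyl C9, its enone methyl C17 and its isopropenyl group C4, C18 and C19. Two enolate alkylations at C10 add C20 and a 3-iodopropyl arm (C1–C3). The key step exploits C4, a gem-dimethyl carbon on C5 and so the Markovnikov carbon of that isopropenyl group. Hydrogen-atom transfer to its CH2 gives the tertiary C4 radical, which nickel couples with the primary C3 iodide. One operation makes the quaternary carbon, ring A and the trans-decalin. The C9 ketone then takes the side chain; C17 is oxidised last.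

Key step: step 3

Remark: compound 3 is carried on as its C6 epimer mixture (trans major), because this centre is planarised again in step 2.

**Step 1**
Reactants: 1 (R)-(−)-carvone
Product: 3 trans-6-methylcarvone (5R,6S; minor 6R epimer carried along), via lithium dienolate 2 (not isolated)
Conditions: LiN(i-Pr)2, THF, −78 °C; then MeI, −78 → 0 °C
Reagents that add atoms: iodomethane, CI
Why: Kinetic α′-deprotonation gives the cross-conjugated dienolate, which is C-methylated (enolate alkylation); the new centre need not be controlled because step 2 planarises it.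

**Step 2**
Reactants: 3 trans-6-methylcarvone; 4 1,3-diiodopropane
Product: 6 (5S,6S)-6-(3-iodopropyl)-6-methylcarvone (iodopropyl arm trans to isopropenyl), via lithium enolate 5 (not isolated)
Conditions: LiN(i-Pr)2, THF, −78 °C; DMPU; then 4 (5 equiv), −78 °C → rt
Reagents that add atoms: 1,3-diiodopropane (4), ICCCI
Why: Enolate alkylation on the face anti to the neighbouring isopropenyl group should place the arm trans to it and the methyl cis, which sets C10; excess diiodide suppresses double alkylation.

**Step 3**
Reactants: 6 (5S,6S)-6-(3-iodopropyl)-6-methylcarvone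
Product: 7 (4aS,8aS)-2,5,5,8a-tetramethyl-4a,5,6,7,8,8a-hexahydronaphthalen-1(4H)-one (trans-fused drim-7-en-9-one core)
Conditions: Fe(acac)3 (30 mol%), NiBr2·diglyme (10 mol%), Mn powder (20 mol%), PhSiH3 (1.5 equiv, slow addition), K2CO3 (2 equiv), DMPU/1,2-dichloroethane, 0.02 M, rt
Reagents that add atoms: none
Why: Proposed new method: an iron hydride formed from Fe(acac)3 and PhSiH3 transfers a hydrogen atom to the terminal CH2 of the isopropenyl group (Markovnikov), giving the tertiary C4 radical, while low-valent nickel inserts into the primary C3–I bond; capture of the radical by the alkylnickel and reductive elimination from trivalent nickel forge the C3–C4 bond, and the divalent iron left behind returns nickel to its low-valent state. The closest known reaction type is the intermolecular metal-hydride/nickel branch-selective hydroalkylation of 1,1-disubstituted olefins with primary alkyl halides to quaternary carbons, run here as a ring closure. Ring A closes in a formal 6-exo Markovnikov mode (bond to the internal olefin carbon, the terminal carbon becoming the second methyl) through a seven-membered nickelacycle. No new stereocentre arises: the trans ring fusion follows from the trans-diequatorial arm at C10 and isopropenyl group at C5 fixed in steps 1 and 2. The step needs hydrogen-atom transfer to the electron-rich isopropenyl group and not to the electron-poor enone, which iron hydrides should respect, and ring closure faster than plain reduction of the olefin or the C–I bond, which the tether, the quaternary C10 (Thorpe–Ingold effect), high dilution and slow silane addition should favour.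

**Step 4**
Reactants: 7 decalin enone
Product: 8 (4aS,8aS)-2,5,5,8a-tetramethyl-1-methylidene-1,4,4a,5,6,7,8,8a-octahydronaphthalene (drima-7,9(11)-diene)
Conditions: Ph3PCH3Br, KOtBu, toluene, 90 °C
Reagents that add atoms: methyltriphenylphosphonium bromide, [Br-].C[P+](c1ccccc1)(c1ccccc1)c1ccccc1
Why: Wittig methylenation; the ketone cannot enolise toward C10, and the small salt-free ylide at elevated temperature should overcome the hindrance; no stereocentre is touched.

**Step 5**
Reactants: 8 drima-7,9(11)-diene
Product: 10 (−)-drimenol [(1S,4aS,8aS)-drim-7-en-11-ol], via B-drimenyl-9-BBN 9 (not isolated)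
Conditions: 9-BBN, THF, 0 °C → rt; then NaOH, H2O2, 0 °C
Reagents that add atoms: hydrogen peroxide, OO
Why: Hydroboration–oxidation; 9-BBN should add to the exocyclic 1,1-disubstituted olefin with boron at C11, and hydrogen is delivered to C9 from the α face anti to the axial C10 methyl, setting C9 (9α-H, CH2OH equatorial).

**Step 6**
Reactants: 10 (−)-drimenol
Product: 11 drimenyl bromide (11-bromodrim-7-ene)
Conditions: CBr4, PPh3, CH2Cl2, 0 °C → rt
Reagents that add atoms: carbon tetrabromide, BrC(Br)(Br)Br
Why: Appel reaction at the primary alcohol under neutral conditions; olefin and C9 are untouched.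

**Step 7**
Reactants: 12 prenyl acetate (3-methylbut-2-enyl acetate)
Product: 13 (E)-4-hydroxy-3-methylbut-2-enyl acetate
Conditions: SeO2 (0.3 equiv), t-BuOOH (3 equiv), CH2Cl2, rt
Reagents that add atoms: selenium dioxide, O=[Se]=O; tert-butyl hydroperoxide, CC(C)(C)OO
Why: Riley allylic oxidation (ene reaction, then [2,3]-sigmatropic shift) should hydroxylate the (E)-methyl selectively, which fixes the E geometry of the later C13=C14 olefin.

**Step 8**
Reactants: 13 (E)-4-hydroxy-3-methylbut-2-enyl acetate
Product: 14 (E)-4-bromo-3-methylbut-2-enyl acetate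
Conditions: CBr4, PPh3, CH2Cl2, −20 → 0 °C
Reagents that add atoms: carbon tetrabromide, BrC(Br)(Br)Br
Why: Appel reaction; direct displacement at the primary allylic carbon should retain the olefin geometry.

**Step 9**
Reactants: 11 drimenyl bromide; 14 (E)-4-bromo-3-methylbut-2-enyl acetate
Product: 16 labda-7,13E-dien-15-yl acetate (5S,9S,10S), via drimenylmagnesium bromide 15 (not isolated)
Conditions: Mg turnings, THF, reflux; then added slowly to 14 and Li2CuCl4 (3 mol%), THF, −78 → −20 °C
Reagents that add atoms: (E)-4-bromo-3-methylbut-2-enyl acetate (14), BrC/C(C)=C/COC(C)=O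
Why: Copper-catalysed Grignard cross-coupling; substitution at the unhindered CH2Br terminus should form C11–C12 with the E olefin preserved, and inverse addition at low temperature should spare the acetate.

**Step 10**
Reactants: 16 labda-7,13E-dien-15-yl acetate
Product: 17 17-hydroxylabda-7,13E-dien-15-yl acetate (5S,9R,10S)
Conditions: SeO2 (0.5 equiv), t-BuOOH (3 equiv), CH2Cl2, 0 °C → rt
Reagents that add atoms: selenium dioxide, O=[Se]=O; tert-butyl hydroperoxide, CC(C)(C)OO
Why: Riley allylic oxidation; selenium should attack C7 with hydrogen taken from the C17 methyl (preferred over the hindered C9 methine), and the [2,3] shift returns the olefin to C7=C8 with oxygen on C17, while the side-chain olefin is deactivated by its allylic acetate.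

**Step 11**
Reactants: 17 17-hydroxylabda-7,13E-dien-15-yl acetate
Product: 18 (5S,9R,10S)-labda-7,13E-diene-15,17-diyl diacetate
Conditions: Ac2O, pyridine, DMAP (cat.), CH2Cl2, rt
Reagents that add atoms: acetic anhydride, CC(=O)OC(C)=O
Why: Acylation of the primary allylic alcohol; no stereocentre or olefin is affected.

**Compound list**

1 | (R)-(−)-carvone | CC(=C)[C@@H]1CC=C(C)C(=O)C1 | starting material
2 | lithium dienolate of 1 (C1=C6 enolate) | CC1=CC[C@@H](C(C)=C)C=C1O[Li] | intermediate
3 | trans-6-methylcarvone, (5R,6S)-2,6-dimethyl-5-(prop-1-en-2-yl)cyclohex-2-en-1-one | O=C1C(C)=CC[C@@H](C(C)=C)[C@@H]1C | intermediate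
4 | 1,3-diiodopropane | ICCCI | starting material
5 | lithium enolate of 3 (tetrasubstituted C1=C6 enolate) | CC1=CC[C@@H](C(C)=C)C(C)=C1O[Li] | intermediate
6 | (5S,6S)-6-(3-iodopropyl)-2,6-dimethyl-5-(prop-1-en-2-yl)cyclohex-2-en-1-one | O=C1C(C)=CC[C@@H](C(C)=C)[C@]1(C)CCCI | intermediate
7 | (4aS,8aS)-2,5,5,8a-tetramethyl-4a,5,6,7,8,8a-hexahydronaphthalen-1(4H)-one | O=C1C(C)=CC[C@H]2C(C)(C)CCC[C@]12C | intermediate
8 | drima-7,9(11)-diene, (4aS,8aS) | C=C1C(C)=CC[C@H]2C(C)(C)CCC[C@]12C | intermediate
9 | B-drimenyl-9-BBN (9-BBN on C11, 9α-H) | C(B3C4CCCC3CCC4)[C@H]1C(C)=CC[C@H]2C(C)(C)CCC[C@]12C | intermediate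
10 | (−)-drimenol, (1S,4aS,8aS)-drim-7-en-11-ol | OC[C@H]1C(C)=CC[C@H]2C(C)(C)CCC[C@]12C | intermediate
11 | drimenyl bromide, 11-bromodrim-7-ene | BrC[C@H]1C(C)=CC[C@H]2C(C)(C)CCC[C@]12C | intermediate
12 | prenyl acetate | CC(C)=CCOC(C)=O | starting material
13 | (E)-4-hydroxy-3-methylbut-2-enyl acetate | OC/C(C)=C/COC(C)=O | intermediate
14 | (E)-4-bromo-3-methylbut-2-enyl acetate | BrC/C(C)=C/COC(C)=O | intermediate
15 | drimenylmagnesium bromide | Br[Mg]C[C@H]1C(C)=CC[C@H]2C(C)(C)CCC[C@]12C | intermediate
16 | labda-7,13E-dien-15-yl acetate | CC(=O)OC/C=C(\C)CC[C@H]1C(C)=CC[C@H]2C(C)(C)CCC[C@]12C | intermediate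
17 | 17-hydroxylabda-7,13E-dien-15-yl acetate | CC(=O)OC/C=C(\C)CC[C@H]1C(CO)=CC[C@H]2C(C)(C)CCC[C@]12C | intermediate
18 | (5S,9R,10S)-labda-7,13E-diene-15,17-diyl diacetate | CC(=O)OC/C=C(\C)CC[C@H]1C(COC(C)=O)=CC[C@H]2C(C)(C)CCC[C@]12C | target

Total step count: 11. Longest linear sequence: 9 steps (steps 1–6 and 9–11).

**Steps most likely to fail**

Step 3 (proposed new method). Capture of the tertiary radical by the tethered alkylnickel may be too slow, so that plain reduction of the olefin or of the C–I bond wins. The fallback makes the same bond by a known hydrogen-atom-transfer Giese cyclisation with a removable activating group. It sets out from 3. The enolate (LiN(i-Pr)2, THF, −78 °C) is alkylated with commercial methyl 2-(bromomethyl)acrylate, again anti to the isopropenyl group, to give the C10 2-(methoxycarbonyl)allyl ketone F1. Fe(acac)3 and PhSiH3 in EtOH/ethylene glycol at 60 °C should then add the tertiary C4 radical to the acrylate CH2 (6-endo) and give the ring A methyl ester F2. LiOH in aqueous THF gives the carboxylic acid F3. Photoredox hydrodecarboxylation (9-mesityl-10-methylacridinium tetrafluoroborate, PhSSPh, 2,6-lutidine, trifluoroethanol, blue light) removes the carboxyl group and comes back to the route at 7.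

Step 10. Site selectivity of the allylic oxidation may be poor, with attack at C6 or at the side-chain olefin. The fallback brings oxygen to C17 through an epoxide and sets out from 16. m-CPBA (1 equiv, CH2Cl2, 0 °C) should epoxidise the more electron-rich ring olefin from the α face to give the 7α,8α-epoxide F4. TMSOTf/DBU in toluene should open it with loss of a C17 proton to the 7α-trimethylsilyloxy-8(17)-ene F5, and dilute HCl in THF frees the allylic alcohol F6. PBr3 (Et2O, 0 °C) gives the transposed primary allylic bromide F7 by SN2′ substitution. KOAc with 18-crown-6 in DMF displaces the bromide and comes back to the route at 18.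

Step 9. The Grignard reagent may attack the acetate or the γ-carbon of 14, losing chemo- or regioselectivity. The fallback turns C11 into a sulfone-stabilised carbanion and sets out from 11. PhSO2Na (DMF, NaI cat., 90 °C) gives drimenyl phenyl sulfone F8. Deprotonation with n-BuLi (THF, −78 °C) and addition of 14 should give the C11-alkylated sulfone F9 by direct substitution only. Na(Hg) with Na2HPO4 in THF/MeOH at −20 °C removes the sulfonyl group and comes back to the route at 16.

**Further compounds**

F1 | step 3 | methyl 2-{[1,3-dimethyl-2-oxo-6-(prop-1-en-2-yl)cyclohex-3-en-1-yl]methyl}prop-2-enoate (arm trans to isopropenyl) | O=C1C(C)=CC[C@@H](C(C)=C)[C@]1(C)CC(=C)C(=O)OC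
F2 | step 3 | methyl ester at C2 of ring A of 7 (C2 epimers) | O=C1C(C)=CC[C@H]2C(C)(C)CC(C(=O)OC)C[C@]12C
F3 | step 3 | carboxylic acid at C2 of ring A of 7 (C2 epimers) | O=C1C(C)=CC[C@H]2C(C)(C)CC(C(=O)O)C[C@]12C
F4 | step 10 | 7α,8α-epoxylabd-13E-en-15-yl acetate | CC(=O)OC/C=C(\C)CC[C@H]1[C@]3(C)O[C@@H]3C[C@H]2C(C)(C)CCC[C@]12C
F5 | step 10 | 7α-trimethylsilyloxylabda-8(17),13E-dien-15-yl acetate | CC(=O)OC/C=C(\C)CC[C@H]1C(=C)[C@H](O[Si](C)(C)C)C[C@H]2C(C)(C)CCC[C@]12C
F6 | step 10 | 7α-hydroxylabda-8(17),13E-dien-15-yl acetate | CC(=O)OC/C=C(\C)CC[C@H]1C(=C)[C@H](O)C[C@H]2C(C)(C)CCC[C@]12C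
F7 | step 10 | 17-bromolabda-7,13E-dien-15-yl acetate | CC(=O)OC/C=C(\C)CC[C@H]1C(CBr)=CC[C@H]2C(C)(C)CCC[C@]12C
F8 | step 9 | drimenyl phenyl sulfone (11-phenylsulfonyldrim-7-ene) | O=S(=O)(C[C@H]1C(C)=CC[C@H]2C(C)(C)CCC[C@]12C)c1ccccc1
F9 | step 9 | 11-(phenylsulfonyl)labda-7,13E-dien-15-yl acetate (C11 epimers) | CC(=O)OC/C=C(\C)CC([C@H]1C(C)=CC[C@H]2C(C)(C)CCC[C@]12C)S(=O)(=O)c1ccccc1
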